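The spring run, charged with half the substrate of the autumn run, reads 98.4 % of target at 60.0 min. The autumn run is the asked flask itself, followed so far, and after its highest reading, 93.2 % at 180 min, its target falls.

| setting | autumn | spring | flask |
|---|---|---|---|
| substrate | 0.050 M | 0.025 M | 0.050 M |
| partner | 0.050 M | 0.050 M | 0.0500 M |
| free catalyst | 1.2 mM | 1.2 mM | 1.2 mM |
| remark | the very flask that is asked about, followed so far | run made earlier |  |
| time |  |  | 25 h |

| run | time / min | target / % |
|---|---|---|
| autumn | 60.0 | 65.5 |
| autumn | 180 | 93.2 |
| autumn | 300 | 88.0 |
| autumn | 480 | 81.2 |
| autumn | 720 | 72.3 |
| autumn | 900 | 65.3 |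
| spring | 10.0 | 25.0 |
| spring | 20.0 | 48.0 |
| spring | 30.0 | 69.6 |
| spring | 40.0 | 85.0 |
| spring | 50.0 | 95.8 |
| spring | 60.0 | 98.4 |

(standard deviation of a reading: 0.5 percentage points)

- ash: change nothing and wait 8.0 h more
- maple: at 25 h add partner, 100 % of the amount charged, then wait 8.0 h
- alder: at 25 h add free catalyst, 50.0 % of the amount charged, then wait 8.0 h
- larch: at 25 h take out 90 % of the target then present, then wait 8.0 h

- removed target is counted in
- the numbers in the tables scatter by 0.5 percentage points (one standard deviation)
- additions bring no volume worth counting

1. target, in percent of the substrate first charged, at 25 h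
2. the remedy with the largest gain of target, or "none" below 2 percentage points (ash / maple / alder / larch / none)
3. target present, with what was taken out counted in, in percent of the substrate first charged, after ash
4. target present, with what was taken out counted in, in percent of the substrate first charged, after maple

So I look at the rate of that fall in the flask. Just after the highest reading it loses 5.2 percentage points in 120 min, and at the end 7 points in 180 min. The late pace is thus 0.897 of the early one, a slowing that a scatter of 0.5 points barely shows. I commit to a first-order loss nevertheless. The logarithm of the reading at 300 min over the reading at 900 min, divided by the time between them, gives 4.97 × 10⁻⁴ min⁻¹, my loss constant, the share of the target present that goes per minute.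

Kept up for the 600 min from the last reading to 25 h, the pace at 900 min costs 19 points. But the pace follows the target, so I put that answer back: the average target lowers the pace by a factor 0.851 and the loss becomes 17 points, and one more round gives 17 points. The rounds end close to what the exponential factor 0.742 gives, and with that factor I reckon 48.5 % at 25 h.

Over 8.0 h more the factor is 0.788, so ash ends at 38.2 %, a gain of −10 points. I reckon maple and alder the same, assuming that the loss constant ignores partner and free catalyst, whose charges stand at 0.050 M and 1.2 mM in both runs. Larch shields 90 % of the target, so its gain is −1 point, better than ash yet below 2 points, and I answer none.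

The forecast differs, saying “the loss is zero-order in target” and giving 42.8 %, larch, 24.9 % and 24.9 %. The flask gives 48.4 %, none, 38.1 % and 38.1 %, with these equations:

    substrate + free catalyst → catalyst intermediate A (k = 250 M⁻¹ min⁻¹)
    partner + catalyst intermediate A ⇌ catalyst intermediate B (K = 28.0 M⁻¹, k = 240 M⁻¹ min⁻¹)
    catalyst intermediate B → by-product + catalyst intermediate C (k = 1.50 min⁻¹)
    catalyst intermediate C → catalyst intermediate D (k = 67.0 min⁻¹)
    catalyst intermediate D → free catalyst + target (k = 2.70 min⁻¹)
    target → over-reaction product (k = 5.00 × 10⁻⁴ min⁻¹)

At 1500 min the flask holds 51.5 % of over-reaction product. The loss constant applied to 48.4 % for 8.0 h gives 38.2 %. Carried from 25 h to 4.0 d it leaves 5.83 %, and the same flask read at 4.0 d holds 5.77 % of target.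

(The earlier runs and the new flask come from a simulation from invented constants; noise was put on by code.)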